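**Plan**

1. Numbering: ring A is the cyclopentanone, ring B the γ-lactone, ring C the δ-lactone. Rings A and B use cyclopenta[c]furan numbering (C1 gem-dimethyl carbon, O2, C3 lactone C=O, C3a methyl-bearing fusion carbon, C4 ketone, C5 spiro carbon, C6, C6a). Ring C is primed (O1', C2'=O, C3' = C5, C4', C5', C6').
2. Retrosynthesis cuts, in order: (i) O1'–C2' and C5'–C6' (lactonisation after a glyoxal-ene reaction of a prenyl group on C5); (ii) C3a–C3 and C3a–CH3 (acyl transfer from a carbonate on the C1 oxygen to the C3a enolate, then methylation); (iii) C4–C5 and C5–C6, which removes C5 with its ester from ring A and leaves a 3-substituted cyclobutanone and an α-prenyl α-diazo ester.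
3. Enabling feature: ketone C4 is flanked by the quaternary carbon C5 that carries an ester carbonyl (C2'), which is the pattern a diazo ester carbon leaves when it inserts next to a ketone. Without C5, the four-membered ring C4–C3a–C6a–C6 has a mirror plane through C4 and C6a, so the insertion can also set C5 and C6a by desymmetrisation.
4. Forward order of rings: cyclobutanone → ring A (one-carbon ring expansion, which also joins the two halves) → ring B (fused γ-lactone) → ring C (spiro δ-lactone).
5. Stereochemistry: C5 and C6a from the ring expansion (absolute sense from a chiral aluminium Lewis acid, relative sense from the substrate); C3a from the enforced cis ring fusion; C5' and C6' from a copper bis(oxazoline)-controlled, anti-selective ene reaction.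

Key step: step 6

Assumption: the ligand antipode named in step 9 is the one expected by analogy with the nearest precedents; if the sense of induction proves opposite, the mirror-image ligand is used and nothing else in the route changes.

**Route**

Step 1
Reactants: 1 methyl 3,3-dimethoxycyclobutane-1-carboxylate
Product: 2 2-(3,3-dimethoxycyclobutyl)propan-2-ol
Conditions: MeMgBr (3 equiv), THF, 0 °C → rt; aq. NH4Cl
Reagents that add atoms: methylmagnesium bromide C[Mg]Br
Why: Double Grignard addition to the ester should give the tertiary alcohol while the dimethyl ketal keeps the ring ketone out of reach; no stereocentre is formed.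

Step 2
Reactants: 2 2-(3,3-dimethoxycyclobutyl)propan-2-ol
Product: 4 2-(3,3-dimethoxycyclobutyl)propan-2-yl methyl carbonate, via lithium alkoxide of the tertiary alcohol 3 (not isolated)
Conditions: n-BuLi (1.05 equiv), THF, −78 → 0 °C; then ClCO2Me (1.3 equiv), 0 °C → rt
Reagents that add atoms: methyl chloroformate COC(=O)Cl
Why: O-Acylation of the lithium alkoxide 3 by the chloroformate should install the methyl carbonate, which protects the tertiary hydroxyl and later serves as the internal donor of the lactone carbonyl C3; no stereocentre is formed.

Step 3
Reactants: 4 2-(3,3-dimethoxycyclobutyl)propan-2-yl methyl carbonate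
Product: 5 methyl 2-(3-oxocyclobutyl)propan-2-yl carbonate
Conditions: TsOH·H2O (10 mol %), acetone/H2O (10:1), rt
Reagents that add atoms: water O
Why: Acid-catalysed ketal hydrolysis should free the cyclobutanone under conditions too mild to ionise the tertiary carbonate, and 5 is achiral with a mirror plane through C1 and C3 of the ring.

Step 4
Reactants: 6 methyl acetoacetate; 7 1-bromo-3-methylbut-2-ene (prenyl bromide)
Product: 8 methyl 2-acetyl-5-methylhex-4-enoate (racemic)
Conditions: K2CO3 (1.5 equiv), acetone, reflux; 6 in slight excess
Reagents that add atoms: none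
Why: Acetoacetic ester alkylation, in which the potassium enolate of 6 is C-alkylated by the allylic bromide (SN2) and the excess of 6 suppresses dialkylation; the new centre is racemic and disappears in step 5.

Step 5
Reactants: 8 methyl 2-acetyl-5-methylhex-4-enoate
Product: 9 methyl 2-diazo-5-methylhex-4-enoate
Conditions: p-ABSA (1.2 equiv), DBU (1.5 equiv), MeCN, 0 °C → rt
Reagents that add atoms: 4-acetamidobenzenesulfonyl azide CC(=O)Nc1ccc(cc1)S(=O)(=O)N=[N+]=[N-]
Why: Deacylative Regitz diazo transfer, in which the enolate of 8 adds to the sulfonyl azide and the acetyl group leaves on the sulfonamide nitrogen, should give the α-alkyl α-diazo ester without touching the alkene.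

Step 6
Reactants: 5 methyl 2-(3-oxocyclobutyl)propan-2-yl carbonate; 9 methyl 2-diazo-5-methylhex-4-enoate
Product: 10 methyl (1R,4R)-4-[2-(methoxycarbonyloxy)propan-2-yl]-1-(3-methylbut-2-en-1-yl)-2-oxocyclopentane-1-carboxylate
Conditions: AlMe3 (20 mol %) and 3,3'-bis(trimethylsilyl)-1,1'-bi-2-naphthol (40 mol %, in the antipode that leads to the 1R,4R product) premixed, toluene, −78 → −40 °C, slow addition of 9 (1.3 equiv)
Reagents that add atoms: none
Why: The aluminium aryloxide activates the cyclobutanone oxygen of 5, the nucleophilic diazo carbon of 9 adds to the carbonyl carbon on the face anti to the C3 side chain, and in the resulting diazonium alkoxide the ring CH2–C(O) bond antiperiplanar to C–N2 shifts to the former diazo carbon as N2 leaves (Tiffeneau–Demjanov-type 1,2-shift), with relief of four-ring strain driving both events. No ring is closed in the usual sense: the five-membered ring arises from the four-membered one by insertion of one carbon between the carbonyl carbon and one α-carbon of the cyclobutanone, and the same event joins the two halves of the carbon skeleton. The closest known reaction type is the Lewis-acid-catalysed ring expansion of cycloalkanones with α-alkyl α-diazoacetates, including its desymmetrising form with BINOL-derived chiral aluminium Lewis acids on 4-substituted cyclohexanones. The quaternary centre C1 and the centre C4 of 10 arise together because 5 has a mirror plane: which of the two enantiotopic CH2–C(O) bonds migrates fixes both, and the chiral aluminium complex decides this by choosing the face of the diazo ester that adds. Their relative configuration (ester trans to the C4 side chain) is controlled by the substrate, since addition anti to the side chain and migration from the rotamer that holds the ester C=O anti to the C–O–Al bond (least dipole repulsion with a one-point Lewis acid, prenyl group turned outward) leave the ester on the face opposite the side chain. The step needs enantiotopic-bond selectivity (ligand) and this diastereoselectivity (substrate); a second homologation is not expected because the product ketone is unstrained and flanked by a quaternary carbon, and the prenyl alkene and the carbonate are inert to the Lewis acid and to the diazo group.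

Step 7
Reactants: 10 methyl (1R,4R)-4-[2-(methoxycarbonyloxy)propan-2-yl]-1-(3-methylbut-2-en-1-yl)-2-oxocyclopentane-1-carboxylate
Product: 12 methyl (3aR,5R,6aR)-1,1,3a-trimethyl-5-(3-methylbut-2-en-1-yl)-3,4-dioxohexahydro-1H-cyclopenta[c]furan-5-carboxylate, via potassium enolate of the fused β-keto lactone 11 (not isolated)
Conditions: KN(SiMe3)2 (1.05 equiv), THF, −78 → 0 °C; then MeI (3 equiv), 0 °C → rt
Reagents that add atoms: iodomethane CI
Why: Intramolecular Claisen-type (Dieckmann-like) acylation, in which the only possible enolate of 10 (C3, between the ketone and the carbon bearing the carbonate arm) attacks the carbonate carbonyl in a 5-exo-trig closure, the expelled methoxide is consumed by the acidic β-keto lactone to give 11, and C-methylation of 11 can only give the cis-fused bicycle, which fixes C3a.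

Step 8
Reactants: 13 3-methylbutan-2-one
Product: 14 3-methyl-2-oxobutanal
Conditions: SeO2 (1.0 equiv), 1,4-dioxane/H2O, reflux; distilled and used fresh
Reagents that add atoms: selenium dioxide O=[Se]=O
Why: Riley oxidation, in which selenium dioxide takes the methyl group of the methyl ketone to the aldehyde (the methine side cannot be taken to a carbonyl), should give the 1,2-dicarbonyl enophile.

Step 9
Reactants: 12 methyl (3aR,5R,6aR)-1,1,3a-trimethyl-5-(3-methylbut-2-en-1-yl)-3,4-dioxohexahydro-1H-cyclopenta[c]furan-5-carboxylate; 14 3-methyl-2-oxobutanal
Product: 16 (3aR,5R,5'S,6'S,6aR)-1,1,3a-trimethyl-6'-(2-methylpropanoyl)-5'-(prop-1-en-2-yl)tetrahydro-1H-spiro[cyclopenta[c]furan-5,3'-pyran]-2',3,4(3aH)-trione (target), via hydroxy ketone ene adduct 15 (not isolated)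
Conditions: [Cu((S,S)-tBu-box)](SbF6)2 (15 mol %; tBu-box = 2,2'-isopropylidenebis[(4S)-4-tert-butyl-2-oxazoline]), 14 (1.1 equiv, slow addition), CH2Cl2, 0 °C → rt; then CSA (20 mol %), toluene, 50 °C
Reagents that add atoms: none
Why: Catalytic asymmetric glyoxal carbonyl-ene reaction, in which the aldehyde of 14, held in a two-point chelate on copper, is attacked on the face left open by the tert-butyl groups by the CH= carbon of the prenyl group with transfer of a methyl hydrogen (C6' set as S by the catalyst, C5' set anti to it through the transition state that turns the metal chelate toward the alkene C–H and away from the CH2 substituent), after which the δ-hydroxy ester 15 should close to the δ-lactone by acid-catalysed transesterification under conditions mild enough to leave the centre next to the ketone untouched.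

**Compound list**

1 | methyl 3,3-dimethoxycyclobutane-1-carboxylate | COC(=O)C1CC(OC)(OC)C1 | starting material
2 | 2-(3,3-dimethoxycyclobutyl)propan-2-ol | CC(C)(O)C1CC(OC)(OC)C1 | intermediate
3 | lithium 2-(3,3-dimethoxycyclobutyl)propan-2-olate | [Li+].[O-]C(C)(C)C1CC(OC)(OC)C1 | intermediate (not isolated)
4 | 2-(3,3-dimethoxycyclobutyl)propan-2-yl methyl carbonate | COC(=O)OC(C)(C)C1CC(OC)(OC)C1 | intermediate
5 | methyl 2-(3-oxocyclobutyl)propan-2-yl carbonate | COC(=O)OC(C)(C)C1CC(=O)C1 | intermediate
6 | methyl acetoacetate | COC(=O)CC(C)=O | starting material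
7 | 1-bromo-3-methylbut-2-ene | CC(C)=CCBr | starting material
8 | methyl 2-acetyl-5-methylhex-4-enoate (racemic) | COC(=O)C(CC=C(C)C)C(C)=O | intermediate
9 | methyl 2-diazo-5-methylhex-4-enoate | COC(=O)C(=[N+]=[N-])CC=C(C)C | intermediate
10 | methyl (1R,4R)-4-[2-(methoxycarbonyloxy)propan-2-yl]-1-(3-methylbut-2-en-1-yl)-2-oxocyclopentane-1-carboxylate | CC(C)=CC[C@]1(C[C@@H](C(C)(C)OC(=O)OC)CC1=O)C(=O)OC | intermediate
11 | potassium enolate (over C3a–C4) of methyl (5R,6aR)-1,1-dimethyl-5-(3-methylbut-2-en-1-yl)-3,4-dioxohexahydro-1H-cyclopenta[c]furan-5-carboxylate | CC(C)=CC[C@]1(C[C@H]2C(C)(C)OC(=O)C2=C1[O-])C(=O)OC.[K+] | intermediate (not isolated)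
12 | methyl (3aR,5R,6aR)-1,1,3a-trimethyl-5-(3-methylbut-2-en-1-yl)-3,4-dioxohexahydro-1H-cyclopenta[c]furan-5-carboxylate | CC(C)=CC[C@]2(C[C@H]3C(C)(C)OC(=O)[C@@]3(C)C2=O)C(=O)OC | intermediate
13 | 3-methylbutan-2-one | CC(C)C(C)=O | starting material
14 | 3-methyl-2-oxobutanal | CC(C)C(=O)C=O | intermediate
15 | methyl (3aR,5R,6aR)-5-[(2S,3S)-3-hydroxy-5-methyl-4-oxo-2-(prop-1-en-2-yl)hexyl]-1,1,3a-trimethyl-3,4-dioxohexahydro-1H-cyclopenta[c]furan-5-carboxylate | C=C(C)[C@H](C[C@]2(C[C@H]3C(C)(C)OC(=O)[C@@]3(C)C2=O)C(=O)OC)[C@H](O)C(=O)C(C)C | intermediate (not isolated)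
16 | (3aR,5R,5'S,6'S,6aR)-1,1,3a-trimethyl-6'-(2-methylpropanoyl)-5'-(prop-1-en-2-yl)tetrahydro-1H-spiro[cyclopenta[c]furan-5,3'-pyran]-2',3,4(3aH)-trione | C=C(C)[C@@H]1C[C@]2(C[C@H]3C(C)(C)OC(=O)[C@@]3(C)C2=O)C(=O)O[C@@H]1C(=O)C(C)C | target

**Step count**

Total: 9 steps. Longest linear sequence: 6 steps (steps 1, 2, 3, 6, 7, 9).

**Steps most likely to fail**

Step 6. The chiral Lewis acid may discriminate poorly between the two enantiotopic CH2–C(O) bonds, or migration may occur from the rotamer with the ester syn to oxygen (chelation), which would give the epimer at the quaternary centre. The fallback sets out from 5 and comes back at 12. The mirror plane is broken first: 5 is added slowly to lithium (S,S)-bis(1-phenylethyl)amide and LiCl in THF at −100 °C. The desymmetrised enolate closes onto its own carbonate on warming, and the resulting β-keto lactone enolate is methylated with MeI to give the fused cyclobutanone (1R,5R)-1,4,4-trimethyl-3-oxabicyclo[3.2.0]heptane-2,7-dione F1. Ring expansion of F1 with 9 under BF3·OEt2 (CH2Cl2, −78 °C) is then controlled by the substrate alone: addition on the convex face, migration of the CH2 rather than the acyl-bearing quaternary carbon, and the ester anti to oxygen. This should give 12 directly, so that step 7 is not needed.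

Step 9. The ene reaction may suffer from a mismatch between the catalyst and the quaternary centre next to the prenyl group (poor facial or anti/syn selectivity), from catalyst inhibition by the 1,3-dicarbonyl units of 12, or from a second ene reaction at the new isopropenyl group. The fallback sets out from 12 and comes back at 15. The prenyl group is made the nucleophile: allylic oxidation (SeO2 0.5 equiv, t-BuOOH, CH2Cl2, rt) should give the (E)-allylic alcohol methyl (3aR,5R,6aR)-5-[(2E)-4-hydroxy-3-methylbut-2-en-1-yl]-1,1,3a-trimethyl-3,4-dioxohexahydro-1H-cyclopenta[c]furan-5-carboxylate F2. Palladium-catalysed borylation (Pd(MeCN)4(BF4)2, B2pin2, DMSO/MeOH, 50 °C) should give the (E)-allylboronate F3. Allylboration of 14 with F3 under a chiral phosphoric acid ((S)-3,3'-bis(2,4,6-triisopropylphenyl)-1,1'-binaphthyl-2,2'-diyl hydrogen phosphate, toluene, −30 °C) passes through a closed chair transition state, so the (E)-boronate should give the anti hydroxy ketone 15 with the acid setting the absolute sense. 15 then lactonises as in the second stage of step 9.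

Step 7. The stabilised enolate 11 may methylate on oxygen, or too slowly at the hindered ring-fusion carbon, so that material is exposed to base for long and opens by retro-Claisen cleavage. The fallback sets out from 10 and comes back at 12. The order of the two bond formations is reversed. The simple ketone enolate is methylated first (LiN(SiMe3)2 with MeI present, THF/DMPU, −78 °C) to give methyl (1R,4R)-4-[2-(methoxycarbonyloxy)propan-2-yl]-3-methyl-1-(3-methylbut-2-en-1-yl)-2-oxocyclopentane-1-carboxylate F4 as both C3 epimers. KN(SiMe3)2 (THF, −78 → 0 °C) then forms the single fully substituted enolate, whose C-acylation by the carbonate builds the quaternary centre. Both epimers of F4 converge, and the cis ring fusion again allows only 12.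

**Further compounds**

F1 | step 6 | (1R,5R)-1,4,4-trimethyl-3-oxabicyclo[3.2.0]heptane-2,7-dione | O=C1C[C@H]2C(C)(C)OC(=O)[C@@]12C
F2 | step 9 | methyl (3aR,5R,6aR)-5-[(2E)-4-hydroxy-3-methylbut-2-en-1-yl]-1,1,3a-trimethyl-3,4-dioxohexahydro-1H-cyclopenta[c]furan-5-carboxylate | OC/C(C)=C/C[C@]2(C[C@H]3C(C)(C)OC(=O)[C@@]3(C)C2=O)C(=O)OC
F3 | step 9 | methyl (3aR,5R,6aR)-1,1,3a-trimethyl-5-[(2E)-3-methyl-4-(4,4,5,5-tetramethyl-1,3,2-dioxaborolan-2-yl)but-2-en-1-yl]-3,4-dioxohexahydro-1H-cyclopenta[c]furan-5-carboxylate | CC1(C)OB(C/C(C)=C/C[C@]2(C[C@H]3C(C)(C)OC(=O)[C@@]3(C)C2=O)C(=O)OC)OC1(C)C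
F4 | step 7 | methyl (1R,4R)-4-[2-(methoxycarbonyloxy)propan-2-yl]-3-methyl-1-(3-methylbut-2-en-1-yl)-2-oxocyclopentane-1-carboxylate (both C3 epimers) | CC(C)=CC[C@]1(C[C@@H](C(C)(C)OC(=O)OC)C(C)C1=O)C(=O)OC
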